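**Plan**

1. Retrosynthesis: the CH2–CH2 bond of the propanoate chain (ester α-carbon to benzylic carbon) is cut first, giving octadecyl acetate (as its enolate) and a benzylic electrophile. The benzylic chloride is then traced back to a dimethylamine, and the ring–CH2 bond (Mannich) is cut to reach 2-methoxyresorcinol.
2. Enabling feature: the benzylic carbon hangs on C1 of the benzene ring, ortho to the oxygen on C2 and para to the oxygen on C4. A phenoxide at either oxygen expels a benzylic leaving group and gives a quinone methide whose exocyclic CH2 takes up the enolate with rearomatization.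
3. Forward order: aminomethylation of the bought arene, bis-silylation, amine-to-chloride exchange, then the chain is joined in the last step by fluoride-triggered quinone methide formation, enolate addition and desilylation in one flask. No ring is formed.
4. Helpers: the NMe2 group (stand-in for the leaving group) is removed in step 3, the two TBS groups (masked phenoxide triggers) in step 4.
5. Stereochemistry: the target has no stereocentre and no stereogenic double bond, so nothing has to be set.

Key step: step 4

Remark: 2-methoxyresorcinol and octadecyl acetate are taken as commercial; the target is achiral, so no stereodescriptor is needed.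

**Step 1**
Reactants: 1 2-methoxybenzene-1,3-diol (2-methoxyresorcinol)
Product: 2 4-[(dimethylamino)methyl]-2-methoxybenzene-1,3-diol
Conditions: 37% aq. CH2O (1.0 equiv), 40% aq. Me2NH (1.0 equiv), 1 in 1.3-fold excess, EtOH, 0 °C → rt
Reagents that add atoms: formaldehyde, C=O; dimethylamine, CNC
Why: Phenol Mannich reaction; the iminium ion attacks C4, ortho to one hydroxyl and para to the other, and since C4 and C6 are equivalent by symmetry and C5 is meta to both oxygens only one mono-adduct is possible, while the excess of 1 should hold back the 4,6-bis-adduct.

**Step 2**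
Reactants: 2 4-[(dimethylamino)methyl]-2-methoxybenzene-1,3-diol
Product: 3 1-[2,4-bis(tert-butyldimethylsilyloxy)-3-methoxyphenyl]-N,N-dimethylmethanamine
Conditions: TBSCl (2.5 equiv), imidazole (5 equiv), DMF, rt → 40 °C
Reagents that add atoms: tert-butyldimethylsilyl chloride (TBSCl), CC(C)(C)[Si](C)(C)Cl
Why: Standard silyl ether formation on both phenols (the tertiary amine is inert); the silyl groups mask the phenoxides that later trigger the quinone methide and keep the benzylic chloride of step 3 from condensing with itself.

**Step 3**
Reactants: 3 1-[2,4-bis(tert-butyldimethylsilyloxy)-3-methoxyphenyl]-N,N-dimethylmethanamine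
Product: 4 2,4-bis(tert-butyldimethylsilyloxy)-3-methoxybenzyl chloride
Conditions: ClCO2Et (1.3 equiv), THF, −78 °C → rt, amine added to the chloroformate; volatiles and carbamate removed in vacuo, 4 used at once
Reagents that add atoms: ethyl chloroformate, CCOC(=O)Cl
Why: von Braun-type dealkylative chlorination with a chloroformate; N-acylation gives an acylammonium chloride whose benzylic C–N bond, activated by the ortho and para silyloxy groups, is cut by chloride in preference to N–CH3, and no acid is formed, so the aryl silyl ethers should survive.

**Step 4**
Reactants: 4 2,4-bis(tert-butyldimethylsilyloxy)-3-methoxybenzyl chloride; 5 octadecyl acetate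
Product: 11 octadecyl 3-(2,4-dihydroxy-3-methoxyphenyl)propanoate (target), via lithium enolate 6 (not isolated), via para-quinone methide 7 (not isolated), via ortho-quinone methide 8 (not isolated), via 2-O-silyl ether 9 (not isolated), via 4-O-silyl ether 10 (not isolated)
Conditions: 5 (4 equiv), LDA (commercial solution, 3.8 equiv), THF, −78 °C; then 4 (1 equiv); then TBAF (1 M in THF, dried over 4 Å MS, 2.5 equiv) dropwise, −78 → −40 °C; AcOH (excess), −40 °C → rt; pH 7 work-up
Reagents that add atoms: none
Why: Fluoride cleaves one aryl silyl ether of 4 at −78 °C and the phenoxide set free expels the benzylic chloride, by 1,6-elimination from O4 (the less hindered silyl ether, giving para-quinone methide 7) or by 1,4-elimination from O2 (giving ortho-quinone methide 8); the α-carbon of lithium enolate 6 then adds to the exocyclic methylene carbon, rearomatization drives the C–C bond formation to the phenoxide of 9 or 10, and the remaining silyl ether falls to the excess fluoride. The closest known reaction types are the conjugate addition of ester and ketone lithium enolates to ortho-quinone methides generated at low temperature by fluoride desilylation of 2-silyloxybenzyl chlorides, and the 1,6-addition of enolates to para-quinone methides. No ring is closed and no stereocentre is formed, since both carbons of the new bond are CH2 groups. The step needs site selectivity for the benzylic carbon, which the substrate secures because 7 and 8 carry the same single electrophilic exocyclic carbon, so the order in which the two silyl ethers fall does not matter and the two phenols need no differentiation. It needs capture of the quinone methide by carbon and not by a phenoxide of another molecule, which slow addition of fluoride into an excess of the enolate at −78 °C should secure, and any direct SN2 alkylation of 6 by 4 leads to the same skeleton. It needs the open hydroxy ester and not the dihydrocoumarin, which should hold because under base the phenoxide, not the octadecanolate, is the better leaving group, and because the acetic acid quench and a non-acidic work-up avoid acid-catalysed lactonization.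

**Compound list**

1 | 2-methoxybenzene-1,3-diol (2-methoxyresorcinol) | COc1c(O)cccc1O | starting material
2 | 4-[(dimethylamino)methyl]-2-methoxybenzene-1,3-diol | CN(C)Cc1ccc(O)c(OC)c1O | intermediate
3 | 1-[2,4-bis(tert-butyldimethylsilyloxy)-3-methoxyphenyl]-N,N-dimethylmethanamine | CN(C)Cc1ccc(O[Si](C)(C)C(C)(C)C)c(OC)c1O[Si](C)(C)C(C)(C)C | intermediate
4 | 2,4-bis(tert-butyldimethylsilyloxy)-3-methoxybenzyl chloride | ClCc1ccc(O[Si](C)(C)C(C)(C)C)c(OC)c1O[Si](C)(C)C(C)(C)C | intermediate
5 | octadecyl acetate | CCCCCCCCCCCCCCCCCCOC(C)=O | starting material
6 | lithium enolate of octadecyl acetate, lithium 1-(octadecyloxy)ethen-1-olate | [Li]OC(=C)OCCCCCCCCCCCCCCCCCC | intermediate (not isolated)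
7 | para-quinone methide, 3-(tert-butyldimethylsilyloxy)-2-methoxy-4-methylidenecyclohexa-2,5-dien-1-one | C=C1C=CC(=O)C(OC)=C1O[Si](C)(C)C(C)(C)C | intermediate (not isolated)
8 | ortho-quinone methide, 3-(tert-butyldimethylsilyloxy)-2-methoxy-6-methylidenecyclohexa-2,4-dien-1-one | C=C1C=CC(O[Si](C)(C)C(C)(C)C)=C(OC)C1=O | intermediate (not isolated)
9 | octadecyl 3-[2-(tert-butyldimethylsilyloxy)-4-hydroxy-3-methoxyphenyl]propanoate (formed as its phenoxide) | CCCCCCCCCCCCCCCCCCOC(=O)CCc1ccc(O)c(OC)c1O[Si](C)(C)C(C)(C)C | intermediate (not isolated)
10 | octadecyl 3-[4-(tert-butyldimethylsilyloxy)-2-hydroxy-3-methoxyphenyl]propanoate (formed as its phenoxide) | CCCCCCCCCCCCCCCCCCOC(=O)CCc1ccc(O[Si](C)(C)C(C)(C)C)c(OC)c1O | intermediate (not isolated)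
11 | octadecyl 3-(2,4-dihydroxy-3-methoxyphenyl)propanoate | CCCCCCCCCCCCCCCCCCOC(=O)CCc1ccc(O)c(OC)c1O | target

**Step count and risks**

Total step count: 4. Longest linear sequence: 4 steps (1 → 2 → 3 → 4 → 11); octadecyl acetate 5 enters in the last step.

Steps most likely to fail:

1. Step 4. The quinone methide may be consumed by self-condensation or by phenoxide capture, and the enolate may be lost to protonation by residual water of the fluoride source, to Claisen self-condensation, or to poor solubility of the long-chain ester at −78 °C. The fallback sets out from 1 and comes back at 11, and forms the same carbon–carbon bond by olefination and reduction. Vilsmeier–Haack formylation of 1 (POCl3, DMF, MeCN, then aqueous hydrolysis) should give 2,4-dihydroxy-3-methoxybenzaldehyde F1. Octadecan-1-ol and bromoacetyl bromide (pyridine, CH2Cl2) give octadecyl bromoacetate F2. With PPh3 in toluene this gives [2-(octadecyloxy)-2-oxoethyl]triphenylphosphonium bromide F3, and aqueous NaOH turns that into the stabilized ylide octadecyl (triphenylphosphoranylidene)acetate F4. Wittig olefination of F1 with an excess of F4 (toluene, rt to 60 °C, in the dark) should give octadecyl (E)-3-(2,4-dihydroxy-3-methoxyphenyl)prop-2-enoate F5. Hydrogenation (H2, Pd/C, EtOAc, rt) then gives 11.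

2. Step 3. The very electron-rich benzylic chloride may ionize during its formation or isolation and be lost by Friedel–Crafts self-alkylation or hydrolysis. The fallback sets out from 3 and comes back at 11, and avoids any benzylic halide and any strongly basic enolate. MeI (MeCN, rt) quaternizes 3 to the storable salt {[2,4-bis(tert-butyldimethylsilyloxy)-3-methoxyphenyl]methyl}trimethylammonium iodide F6. Octadecyl acetate 5 is converted (LDA, TBSCl, THF/DMPU, −78 °C) into its silyl ketene acetal tert-butyl(dimethyl){[1-(octadecyloxy)ethenyl]oxy}silane F7. CsF in MeCN/CH2Cl2 at rt desilylates F6, trimethylamine leaves, and the quinone methide is taken up by the neutral ketene acetal in a Mukaiyama–Michael type addition with silyl transfer. This should give octadecyl 3-[2,4-bis(tert-butyldimethylsilyloxy)-3-methoxyphenyl]propanoate F8. TBAF/AcOH (THF, 0 °C) then gives 11.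

3. Step 1. Aminomethylation may run on to C6 as well, and the electron-rich aminophenol may degrade oxidatively during isolation. The fallback sets out from 1 and comes back at 2, and brings the carbon in at the aldehyde level, where the first substitution deactivates the ring against a second. Vilsmeier–Haack formylation of 1 gives 2,4-dihydroxy-3-methoxybenzaldehyde F9 (the same aldehyde as F1). Reductive amination with Me2NH and NaBH(OAc)3 (THF, AcOH, rt) gives 2.

**Further compounds**

F1 | step 4 | 2,4-dihydroxy-3-methoxybenzaldehyde | O=Cc1ccc(O)c(OC)c1O
F2 | step 4 | octadecyl bromoacetate | CCCCCCCCCCCCCCCCCCOC(=O)CBr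
F3 | step 4 | [2-(octadecyloxy)-2-oxoethyl]triphenylphosphonium bromide | CCCCCCCCCCCCCCCCCCOC(=O)C[P+](c1ccccc1)(c1ccccc1)c1ccccc1.[Br-]
F4 | step 4 | octadecyl (triphenylphosphoranylidene)acetate | CCCCCCCCCCCCCCCCCCOC(=O)C=P(c1ccccc1)(c1ccccc1)c1ccccc1
F5 | step 4 | octadecyl (E)-3-(2,4-dihydroxy-3-methoxyphenyl)prop-2-enoate | CCCCCCCCCCCCCCCCCCOC(=O)/C=C/c1ccc(O)c(OC)c1O
F6 | step 3 | {[2,4-bis(tert-butyldimethylsilyloxy)-3-methoxyphenyl]methyl}trimethylammonium iodide | C[N+](C)(C)Cc1ccc(O[Si](C)(C)C(C)(C)C)c(OC)c1O[Si](C)(C)C(C)(C)C.[I-]
F7 | step 3 | tert-butyl(dimethyl){[1-(octadecyloxy)ethenyl]oxy}silane | C=C(O[Si](C)(C)C(C)(C)C)OCCCCCCCCCCCCCCCCCC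
F8 | step 3 | octadecyl 3-[2,4-bis(tert-butyldimethylsilyloxy)-3-methoxyphenyl]propanoate | CCCCCCCCCCCCCCCCCCOC(=O)CCc1ccc(O[Si](C)(C)C(C)(C)C)c(OC)c1O[Si](C)(C)C(C)(C)C
F9 | step 1 | 2,4-dihydroxy-3-methoxybenzaldehyde | O=Cc1ccc(O)c(OC)c1O
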